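## Retrosynthetic overview

1. Target ⇒ free C8–OH from its silyl ether, cut the C5 angelate and re-oxidise C5. This gives a 2-crotonoyl-2-hydroxycycloheptanone fused to the α-methylene-γ-lactone.
2. Key disconnection: the C1–C10 bond goes back to a C5–C10 bond. In the forward direction this is an α-ketol 1,2-shift (six-ring → seven-ring) of a 1-hydroxycyclohexyl vicinal diketone. It builds the cycloheptane and the C1 carbinol in one event.
3. Vicinal diketone ⇒ diazo-aldol adduct (oxygen transfer to the diazo carbon) ⇒ lactone-fused cyclohexanone + (E)-1-diazopent-3-en-2-one. The α-methylene lactone is carried as its Mannich base.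
4. Lactone-fused cyclohexanone ⇒ Johnson–Claisen (C7–C11), dihydroxylation/lactonisation (C6–O) and methylation (C10) on (S)-4-hydroxycyclohexenone (C8).
5. Ring order: six-membered carbocycle (bought) → γ-lactone (step 5) → enlargement to the seven-membered ring (step 11).

Assumption: compound 1 is bought as the single (S) enantiomer.

Atom labels (target):
- C1 = C(OH)(crotonoyl); C2–C4 and C15 = crotonoyl chain.
- C5 = CH–O-angelate; C6 = CH–O(lactone); C7 = ring-fusion CH; C8 = CH–OH; C9 = CH2; C10 = CH–CH3.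
- C11/C12/C13 = lactone α-carbon / C=O / =CH2.
- "Top face" carries C8–O, C7–C11 and C5–O. "Bottom face" carries C6–O, the C10 methyl and C1–OH.

## Route

Step 1
Reactants: 1 (S)-4-hydroxycyclohex-2-en-1-one
Product: 2 (S)-4-(tert-butyldimethylsilyloxy)cyclohex-2-en-1-one
Conditions: TBSCl, imidazole, DMF, 0 °C to rt
Reagents that add atoms: TBSCl CC(C)(C)[Si](C)(C)Cl
Why: Standard imidazole-promoted silylation of the secondary alcohol; the purchased C8 stereocentre (S) is untouched and relays all later centres.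

Step 2
Reactants: 2 (S)-4-(tert-butyldimethylsilyloxy)cyclohex-2-en-1-one
Product: 3 (4S,6S)-4-(tert-butyldimethylsilyloxy)-6-methylcyclohex-2-en-1-one
Conditions: LiN(iPr)2, THF, −78 °C; MeI, DMPU, −78 to −40 °C
Reagents that add atoms: methyl iodide CI
Why: Kinetic α′-deprotonation and alkylation, in which MeI enters axially on the face opposite the C8 silyloxy group (1,3-relationship) and gives the trans-4,6 product (C10 S).

Step 3
Reactants: 3 (4S,6S)-4-(tert-butyldimethylsilyloxy)-6-methylcyclohex-2-en-1-one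
Product: 4 (1R,4S,6S)-4-(tert-butyldimethylsilyloxy)-6-methylcyclohex-2-en-1-ol
Conditions: NaBH4, CeCl3·7H2O, MeOH, −78 °C
Reagents that add atoms: none
Why: Luche 1,2-reduction with axial hydride attack from the bottom face gives the equatorial C5 alcohol on the top face, trans to the methyl group and cis to C8–O.

Step 4
Reactants: 4 (1R,4S,6S)-4-(tert-butyldimethylsilyloxy)-6-methylcyclohex-2-en-1-ol; 5 trimethyl orthoacetate
Product: 7 methyl 2-[(1R,4S,6S)-6-(tert-butyldimethylsilyloxy)-4-methylcyclohex-2-en-1-yl]acetate, via mixed ketene acetal 6 (not isolated)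
Conditions: 5 (6 equiv), EtCO2H (cat.), xylene, 140 °C, MeOH distilled off
Reagents that add atoms: none
Why: Johnson–Claisen orthoester rearrangement, whose suprafacial shift moves chirality from C5–O to C7, so the C7–C11 bond forms on the top face cis to C8–O, a relationship that conjugate addition to 3 would not give.

Step 5
Reactants: 7 methyl 2-[(1R,4S,6S)-6-(tert-butyldimethylsilyloxy)-4-methylcyclohex-2-en-1-yl]acetate
Product: 9 (3aR,4S,6S,7S,7aR)-4-(tert-butyldimethylsilyloxy)-7-hydroxy-6-methylhexahydro-1-benzofuran-2(3H)-one, via diol ester 8 (not isolated)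
Conditions: OsO4 (2 mol %), NMO, acetone/H2O, rt; then PPTS (cat.), toluene, 80 °C
Reagents that add atoms: N-methylmorpholine N-oxide C[N+]1([O-])CCOCC1; water O
Why: Upjohn dihydroxylation from the bottom face (opposite the axial C8 silyl ether and the C7 chain) sets C6–O, and acid-catalysed lactonisation then closes the diequatorial trans-fused γ-lactone on C6–OH only, because the axial C5–OH cannot reach the ester.

Step 6
Reactants: 9 (3aR,4S,6S,7S,7aR)-4-(tert-butyldimethylsilyloxy)-7-hydroxy-6-methylhexahydro-1-benzofuran-2(3H)-one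
Product: 10 (3aR,4S,6S,7S,7aR)-4-(tert-butyldimethylsilyloxy)-3-[(dimethylamino)methyl]-7-hydroxy-6-methylhexahydro-1-benzofuran-2(3H)-one (C3 epimers)
Conditions: LiN(iPr)2 (2.3 equiv), THF, −78 °C; CH2=NMe2+ I−, −78 °C to rt; H2O
Reagents that add atoms: dimethyl(methylidene)ammonium iodide C=[N+](C)C.[I-]
Why: Mannich-type aminomethylation of the lactone α-carbon (the free OH is tied up as its alkoxide) installs C13 as a masked α-methylene group that is inert to the carbanion of step 9; the C11 configuration is lost later and does not matter.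

Step 7
Reactants: 10 (3aR,4S,6S,7S,7aR)-4-(tert-butyldimethylsilyloxy)-3-[(dimethylamino)methyl]-7-hydroxy-6-methylhexahydro-1-benzofuran-2(3H)-one (C3 epimers)
Product: 11 (3aR,4S,6S,7aR)-4-(tert-butyldimethylsilyloxy)-3-[(dimethylamino)methyl]-6-methylhexahydro-1-benzofuran-2,7-dione (C3 epimers)
Conditions: (nPr4N)RuO4 (5 mol %), NMO, 4 Å MS, CH2Cl2, rt
Reagents that add atoms: none
Why: Neutral Ley–Griffith oxidation of the hindered axial alcohol; C6–O and the C10 methyl are both equatorial next to the new ketone, so neither centre is at risk of epimerisation.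

Step 8
Reactants: 12 (E)-pent-3-en-2-one
Product: 14 (E)-1-diazopent-3-en-2-one, via trifluoroacetyl diketone 13 (not isolated)
Conditions: LiN(SiMe3)2, THF, −78 °C; CF3CO2CH2CF3; aq HCl wash; then MsN3, Et3N, H2O (1 equiv), MeCN, rt
Reagents that add atoms: methanesulfonyl azide CS(=O)(=O)N=[N+]=[N-]
Why: Detrifluoroacetylative diazo transfer (activated Regitz transfer) is the reliable access to α′-diazo enones, which form poorly from enoyl chlorides and diazomethane; the E alkene is kept.

Step 9
Reactants: 11 (3aR,4S,6S,7aR)-4-(tert-butyldimethylsilyloxy)-3-[(dimethylamino)methyl]-6-methylhexahydro-1-benzofuran-2,7-dione (C3 epimers); 14 (E)-1-diazopent-3-en-2-one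
Product: 15 (3aR,4S,6S,7R,7aR)-4-(tert-butyldimethylsilyloxy)-7-[(3E)-1-diazo-2-oxopent-3-en-1-yl]-3-[(dimethylamino)methyl]-7-hydroxy-6-methylhexahydro-1-benzofuran-2(3H)-one
Conditions: 14, LiN(iPr)2, THF, −78 °C; then 11; AcOH quench at −78 °C
Reagents that add atoms: none
Why: Aldol-type addition of a lithiated α-diazo ketone to a cyclohexanone, in which the bulky planar nucleophile attacks equatorially, so C5 carries an axial OH (bottom face) and an equatorial C1 chain.

Step 10
Reactants: 15 (3aR,4S,6S,7R,7aR)-4-(tert-butyldimethylsilyloxy)-7-[(3E)-1-diazo-2-oxopent-3-en-1-yl]-3-[(dimethylamino)methyl]-7-hydroxy-6-methylhexahydro-1-benzofuran-2(3H)-one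
Product: 17 (3E)-1-[(3aR,4S,6S,7S,7aR)-4-(tert-butyldimethylsilyloxy)-7-hydroxy-6-methyl-3-methylidene-2-oxooctahydro-1-benzofuran-7-yl]pent-3-ene-1,2-dione, via amine N-oxide 16 (not isolated)
Conditions: DMDO (3.1 equiv, acetone), CH2Cl2, −40 °C to rt
Reagents that add atoms: dimethyldioxirane CC1(C)OO1
Why: Dioxirane oxygen transfer turns the diazo carbon into the C1 ketone with loss of N2 and also oxidises the amine, whose N-oxide undergoes Cope elimination on warming to reveal the α-methylene lactone; the electron-poor alkenes are epoxidised far more slowly.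

Step 11
Reactants: 17 (3E)-1-[(3aR,4S,6S,7S,7aR)-4-(tert-butyldimethylsilyloxy)-7-hydroxy-6-methyl-3-methylidene-2-oxooctahydro-1-benzofuran-7-yl]pent-3-ene-1,2-dione
Product: 18 (3aR,4S,6S,7R,8aR)-7-[(2E)-but-2-enoyl]-4-(tert-butyldimethylsilyloxy)-7-hydroxy-6-methyl-3-methylidenehexahydro-2H-cyclohepta[b]furan-2,8(3H)-dione
Conditions: Cu(OTf)2 (10 mol %), 2,2'-(propane-2,2-diyl)bis(4,4-dimethyl-2-oxazoline) (11 mol %), 4 Å MS, ClCH2CH2Cl, 40 °C
Reagents that add atoms: none
Why: Proposed new method: a divalent-copper bisoxazoline Lewis acid activates the vicinal diketone while the axial C5–OH hydrogen-bonds to the C1 carbonyl oxygen, which holds O–C5–C1–O syn-periplanar with the crotonoyl carbonyl pointing to the top face; the electron-richer C5–C10 bond (not C5–C6, which bears the acyloxy group) then shifts to C1 with retention at C10, so the six-ring becomes the seven-ring, C5 becomes the ketone, and C1 is created stereospecifically with OH on the bottom face and crotonoyl on the top face; the driving forces are loss of vicinal-dicarbonyl repulsion, relief of the crowded quaternary C5 and of the trans-lactone/chair strain, and tighter chelation of the product; the closest known reaction type is the Lewis-acid-catalysed α-ketol (acyloin) rearrangement of β-hydroxy-α-dicarbonyl compounds to α-hydroxy-β-dicarbonyl compounds, to my knowledge not yet shown for a six-to-seven enlargement or for an enone-diketone in a polyfunctional, stereodefined cyclohexanol.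

Step 12
Reactants: 18 (3aR,4S,6S,7R,8aR)-7-[(2E)-but-2-enoyl]-4-(tert-butyldimethylsilyloxy)-7-hydroxy-6-methyl-3-methylidenehexahydro-2H-cyclohepta[b]furan-2,8(3H)-dione
Product: 19 (3aR,4S,6S,7S,8S,8aR)-7-[(2E)-but-2-enoyl]-4-(tert-butyldimethylsilyloxy)-7,8-dihydroxy-6-methyl-3-methylideneoctahydro-2H-cyclohepta[b]furan-2-one
Conditions: Me4NBH(OAc)3, MeCN/AcOH, −30 °C
Reagents that add atoms: none
Why: Hydroxyl-directed (Evans–Saksena type) reduction, in which boron binds C1–OH and delivers hydride from the bottom face to the more electrophilic saturated C5 ketone, giving the trans-diol (C5–OH on the top face) while the conjugated C2 ketone and the methylene lactone are spared.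

Step 13
Reactants: 19 (3aR,4S,6S,7S,8S,8aR)-7-[(2E)-but-2-enoyl]-4-(tert-butyldimethylsilyloxy)-7,8-dihydroxy-6-methyl-3-methylideneoctahydro-2H-cyclohepta[b]furan-2-one; 20 angelic acid [(Z)-2-methylbut-2-enoic acid]
Product: 22 (3aR,4S,6S,7S,8S,8aR)-7-[(2E)-but-2-enoyl]-4-(tert-butyldimethylsilyloxy)-7-hydroxy-6-methyl-3-methylidene-2-oxooctahydro-2H-cyclohepta[b]furan-8-yl (2Z)-2-methylbut-2-enoate, via mixed anhydride 21 (not isolated)
Conditions: 20, 2,4,6-trichlorobenzoyl chloride, Et3N, toluene, rt; then 19, 75 °C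
Reagents that add atoms: none
Why: Yamaguchi-type mixed-anhydride esterification run without a nucleophilic catalyst keeps the Z geometry and acylates only the secondary C5–OH, since C1–OH is tertiary and C8–O is silylated.

Step 14
Reactants: 22 (3aR,4S,6S,7S,8S,8aR)-7-[(2E)-but-2-enoyl]-4-(tert-butyldimethylsilyloxy)-7-hydroxy-6-methyl-3-methylidene-2-oxooctahydro-2H-cyclohepta[b]furan-8-yl (2Z)-2-methylbut-2-enoate
Product: 23 CNP0206014.2 (3aS,4S,6S,7S,8S,8aR)-7-[(2E)-but-2-enoyl]-4,7-dihydroxy-6-methyl-3-methylidene-2-oxooctahydro-2H-cyclohepta[b]furan-8-yl (2Z)-2-methylbut-2-enoate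
Conditions: HF·pyridine, THF, 0 °C to rt
Reagents that add atoms: none
Why: Buffered acidic fluoride desilylation frees C8–OH without base, so the enone, angelate, methylene lactone and the 6,12-lactone regiochemistry are preserved.

## Compound list

1 | (S)-4-hydroxycyclohex-2-en-1-one | O=C1C=C[C@@H](O)CC1 | starting material
2 | (S)-4-(tert-butyldimethylsilyloxy)cyclohex-2-en-1-one | O=C1C=C[C@@H](O[Si](C)(C)C(C)(C)C)CC1 | intermediate
3 | (4S,6S)-4-(tert-butyldimethylsilyloxy)-6-methylcyclohex-2-en-1-one | O=C1C=C[C@@H](O[Si](C)(C)C(C)(C)C)C[C@@H]1C | intermediate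
4 | (1R,4S,6S)-4-(tert-butyldimethylsilyloxy)-6-methylcyclohex-2-en-1-ol | O[C@H]1C=C[C@@H](O[Si](C)(C)C(C)(C)C)C[C@@H]1C | intermediate
5 | trimethyl orthoacetate | CC(OC)(OC)OC | starting material
6 | mixed ketene acetal (1-methoxyvinyl ether of 4) | C=C(OC)O[C@H]1C=C[C@@H](O[Si](C)(C)C(C)(C)C)C[C@@H]1C | intermediate
7 | methyl 2-[(1R,4S,6S)-6-(tert-butyldimethylsilyloxy)-4-methylcyclohex-2-en-1-yl]acetate | COC(=O)C[C@@H]1C=C[C@@H](C)C[C@@H]1O[Si](C)(C)C(C)(C)C | intermediate
8 | methyl 2-[(1R,2R,3S,4S,6S)-6-(tert-butyldimethylsilyloxy)-2,3-dihydroxy-4-methylcyclohexyl]acetate | COC(=O)C[C@@H]1[C@@H](O)[C@@H](O)[C@@H](C)C[C@@H]1O[Si](C)(C)C(C)(C)C | intermediate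
9 | (3aR,4S,6S,7S,7aR)-4-(tert-butyldimethylsilyloxy)-7-hydroxy-6-methylhexahydro-1-benzofuran-2(3H)-one | C1C(=O)O[C@@H]2[C@@H]1[C@@H](O[Si](C)(C)C(C)(C)C)C[C@H](C)[C@@H]2O | intermediate
10 | 3-[(dimethylamino)methyl] derivative of 9 (C3 epimers) | CN(C)CC1C(=O)O[C@@H]2[C@@H]1[C@@H](O[Si](C)(C)C(C)(C)C)C[C@H](C)[C@@H]2O | intermediate
11 | (3aR,4S,6S,7aR)-4-(tert-butyldimethylsilyloxy)-3-[(dimethylamino)methyl]-6-methylhexahydro-1-benzofuran-2,7-dione (C3 epimers) | CN(C)CC1C(=O)O[C@@H]2[C@@H]1[C@@H](O[Si](C)(C)C(C)(C)C)C[C@H](C)C2=O | intermediate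
12 | (E)-pent-3-en-2-one | C/C=C/C(C)=O | starting material
13 | (E)-1,1,1-trifluorohept-5-ene-2,4-dione | C/C=C/C(=O)CC(=O)C(F)(F)F | intermediate
14 | (E)-1-diazopent-3-en-2-one | C/C=C/C(=O)C=[N+]=[N-] | intermediate
15 | diazo-aldol adduct (C5 R: OH bottom face, chain equatorial) | CN(C)CC1C(=O)O[C@@H]2[C@@H]1[C@@H](O[Si](C)(C)C(C)(C)C)C[C@H](C)[C@@]2(O)C(=[N+]=[N-])C(=O)/C=C/C | intermediate
16 | amine N-oxide of the hydroxy vicinal diketone | C[N+](C)([O-])CC1C(=O)O[C@@H]2[C@@H]1[C@@H](O[Si](C)(C)C(C)(C)C)C[C@H](C)[C@@]2(O)C(=O)C(=O)/C=C/C | intermediate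
17 | 1-hydroxycyclohexyl vicinal diketone with α-methylene lactone | C=C1C(=O)O[C@@H]2[C@@H]1[C@@H](O[Si](C)(C)C(C)(C)C)C[C@H](C)[C@@]2(O)C(=O)C(=O)/C=C/C | intermediate
18 | ring-enlarged 2-crotonoyl-2-hydroxycycloheptanone | C=C1C(=O)O[C@@H]2[C@@H]1[C@@H](O[Si](C)(C)C(C)(C)C)C[C@H](C)[C@@](O)(C(=O)/C=C/C)C2=O | intermediate
19 | C1,C5 trans-diol | C=C1C(=O)O[C@@H]2[C@@H]1[C@@H](O[Si](C)(C)C(C)(C)C)C[C@H](C)[C@@](O)(C(=O)/C=C/C)[C@H]2O | intermediate
20 | angelic acid | C/C=C(/C)C(=O)O | starting material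
21 | angelic 2,4,6-trichlorobenzoic anhydride | C/C=C(/C)C(=O)OC(=O)c1c(Cl)cc(Cl)cc1Cl | intermediate
22 | C8-O-TBS ether of the target | C=C1C(=O)O[C@@H]2[C@@H]1[C@@H](O[Si](C)(C)C(C)(C)C)C[C@H](C)[C@@](O)(C(=O)/C=C/C)[C@H]2OC(=O)/C(C)=C\C | intermediate
23 | CNP0206014.2 | C=C1C(=O)O[C@@H]2[C@@H]1[C@@H](O)C[C@H](C)[C@@](O)(C(=O)/C=C/C)[C@H]2OC(=O)/C(C)=C\C | target

## Step count and risks

Total step count: 14. Longest linear sequence: 13 (steps 1–7 and 9–14).

Three steps most likely to fail:

**Step 9** (addition of lithiated 14 to the hindered, enolisable ketone 11).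
- The fallback sets out from 11 (with 12) and comes back at 15.
- The kinetic lithium enolate of 12 is transmetalated with CeCl3 and added to 11. This cerium aldol is far less basic, and it gives the β-hydroxy ketone F1.
- The diazo group is then introduced after the C–C bond. F1 is trifluoroacetylated at C1 with LiN(SiMe3)2 and CF3CO2CH2CF3 to the trifluoroacetyl ketone F2, and MsN3/Et3N converts this into 15.

**Step 11** (the proposed new ring enlargement; equilibrium position and competing acyl shifts are unknown).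
- The fallback uses known chemistry, sets out from 15 and comes back at 18.
- Rh2(OAc)4 in CH2Cl2 expels N2. The rhodium carbenoid undergoes the established 1,2-alkyl shift of α-diazo-β-hydroxy carbonyl compounds, again with C10 migrating. The product is the ring-enlarged 2-crotonoylcycloheptanone F3, which is enolised at C1.
- DMDO then hydroxylates the enol at C1 and oxidises the amine, and the resulting amine N-oxide F4 eliminates to 18.
- In this variant C1 is set by reagent approach and not by a stereospecific shift, and attack anti to the C10 methyl would favour the unwanted C1 epimer, so this weaker variant may need epimer separation.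

**Step 12** (chemoselectivity between the C5 and C2 carbonyl groups, and the face of hydride delivery).
- The fallback sets out from 18 and comes back at 19.
- Excess Me4NBH(OAc)3 at 0 °C is allowed to reduce both carbonyl groups that flank the directing C1–OH, giving the triol F5.
- MnO2 in CH2Cl2 then re-oxidises only the allylic C2 carbinol and gives 19.

## Further compounds

F1 | step 9 | β-hydroxy ketone from the cerium aldol of 12 with 11 | CN(C)CC1C(=O)O[C@@H]2[C@@H]1[C@@H](O[Si](C)(C)C(C)(C)C)C[C@H](C)[C@@]2(O)CC(=O)/C=C/C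
F2 | step 9 | C1-trifluoroacetyl derivative of F1 | CN(C)CC1C(=O)O[C@@H]2[C@@H]1[C@@H](O[Si](C)(C)C(C)(C)C)C[C@H](C)[C@@]2(O)C(C(=O)/C=C/C)C(=O)C(F)(F)F
F3 | step 11 | ring-enlarged 2-crotonoylcycloheptanone (Mannich base, C1 enolisable) | CN(C)CC1C(=O)O[C@@H]2[C@@H]1[C@@H](O[Si](C)(C)C(C)(C)C)C[C@H](C)C(C(=O)/C=C/C)C2=O
F4 | step 11 | amine N-oxide of C1-hydroxylated F3 | C[N+](C)([O-])CC1C(=O)O[C@@H]2[C@@H]1[C@@H](O[Si](C)(C)C(C)(C)C)C[C@H](C)[C@@](O)(C(=O)/C=C/C)C2=O
F5 | step 12 | C1,C2,C5-triol (C2 epimers) | C=C1C(=O)O[C@@H]2[C@@H]1[C@@H](O[Si](C)(C)C(C)(C)C)C[C@H](C)[C@@](O)(C(O)/C=C/C)[C@H]2O
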